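We must choose one temperature for a flask stirred 80 min, and two colleagues disagree on how to choose it.

| flask | substrate | coupling partner | free catalyst | second catalyst | temperature | remark | time |
|---|---|---|---|---|---|---|---|
| green | 0.50 M | 0.75 equiv | 4.8 mol% | 1 mol% | −20 °C | run made earlier |  |
| amber | 0.50 M | 3 equiv | 4.8 mol% | 1 mol% | 15 °C | run made earlier |  |
| zeta | 0.50 M | 1.50 equiv | 4.8 mol% | 1 mol% | 5 °C |  | 80 min |
| delta | 0.50 M | 1.50 equiv | 4.8 mol% | 1 mol% | 25 °C |  | 80 min |
| eta | 0.50 M | 1.50 equiv | 4.8 mol% | 1 mol% | −15 °C |  | 80 min |
| beta | 0.50 M | 1.50 equiv | 4.8 mol% | 1 mol% | 45 °C |  | 80 min |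

- green (time / min: target / %): 30.0: 0.5; 60.0: 3.4; 90.0: 5.8; 150: 10.7; 180: 13.4
- amber (time / min: target / %): 3.00: 4.1; 5.00: 7.8; 10.0: 15.9; 15.0: 19.9; 25.0: 26.9; 40.0: 32.1

(each reading ± 0.5 percentage points)

- the flask with the highest amount of target, in percent of the substrate charged ("all alike" if they lie within 1.5 percentage points) (zeta / delta / eta / beta / all alike)
- final target, as a percentage of the substrate charged, in zeta
- final target, as a percentage of the substrate charged, in delta
- final target, as a percentage of the substrate charged, in eta
- final target, as a percentage of the substrate charged, in beta



Both start from the same rates. After its lag, the green run climbs by a fraction 8.33 × 10⁻⁴ min⁻¹ of the charge each minute, and the amber run begins at 0.0169 min⁻¹. These two runs differ in both temperature and coupling partner, so the colleagues cannot separate the two effects. They charge the whole ratio to warming and spread it evenly, in the logarithm, over temperature. That gives zeta an early rate of 0.00714 min⁻¹.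

The amber rate then sinks to 0.00347 min⁻¹. Read as a steady fade, pseudo-first-order in form, this means a life of 16.4 min. Adding the late rate times that life to the target at the middle of the last interval gives an amber ceiling of 35.2%.

The quantity that sorts the flasks is the fill ratio, the target the early rate would make over the asked time divided by that ceiling. On this reckoning a ratio of one is the zero of the scale: below it a flask is short of minutes, and above it the flask meets the ceiling. Zeta stands at 1.62, above one. Eta stands at 0.291, which is a reach of 10.2%, and delta stands at 9.05.

The first colleague treats the symmetric case as the baseline: if rate and fade warm alike, their quotient, the ceiling, stays put. The second colleague points out that the green run shows no fade over 120 min, while the amber life is much shorter than that span, so the fade must warm faster and the ceiling must fall with heat. I side with the first colleague: eta at its reach, and the warmer flasks about level at the ceiling.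

The forecast sides with the second colleague, naming zeta and giving 34% there, 13% in delta, 11.5% in eta and 4% in beta, on the ground that “deactivation has a higher activation energy than turnover”.

The simulation puts zeta first with 33.0%, under its reach of 57.1%, as a fill ratio above one says. Delta gives 29.9% and eta 10.6%. The falling ceiling has its region at the hot end, where beta holds 13.8%, well under the amber ceiling, with 0% of the substrate left.

    second catalyst → spent catalyst (k = 0.0340 min⁻¹, Ea = 94.0 kJ mol⁻¹)
    2 substrate → self-condensation product (k = 0.240 M⁻¹ min⁻¹, Ea = 70.0 kJ mol⁻¹)
    intermediate → side product (k = 0.140 min⁻¹, Ea = 77.0 kJ mol⁻¹)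
    coupling partner + second catalyst + intermediate → second catalyst + target (k = 220 M⁻² min⁻¹, Ea = 36.0 kJ mol⁻¹)
    substrate + free catalyst → free catalyst + intermediate (k = 2.40 M⁻¹ min⁻¹, Ea = 55.0 kJ mol⁻¹)
    (constants at 25 °C)

Read at 30 min, zeta has a fill ratio of 0.608, below one; the early rate gives 21.4% by then, and zeta already falls short of that, holding 18.7%.

The runs were generated by integration for an exercise.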